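**Plan**
1. Retrosynthesis: the C13 acetate and the C15=C17 methylene are removed, then the 14-membered ring is cut at C3=C4 and at C7=C8. The excised piece, C4(Me)–C5–C6–C7 between the two trisubstituted ring olefins, is exactly the four ring carbons and the methyl group of 1-methylcyclobutene.
2. The remaining cis-γ-lactone (C1, C2, C15, C16, O) carries a C2 vinyl group and a C8 isopropenyl end. It is cut at C1–C15 (alkynylalane on a C1–C2 epoxy alcohol) and at C13–C14 (vinylogous aldol of a C8–C13 enal with a crotonate dienolate).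
3. Forward: the chain is joined first, the C11–C12 epoxide, the C1–C2 epoxide, the γ-lactone (first ring) and the vinyl group follow. One metathesis cascade with 1-methylcyclobutene then forms C3=C4, C7=C8 and the 14-membered ring (second ring); α-methylenation and the acetate come last.
4. Stereochemistry: C11, C12 and C13 come from a Sharpless kinetic resolution with D-(−)-diisopropyl tartrate. C2 comes from a Sharpless epoxidation with L-(+)-diethyl tartrate and C1 from SN2 inversion of that epoxide (cis-lactone). 3E and 7E arise in the metathesis step.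

Key step: step 12

Remark: locants C1–C17 follow the cembrane-type numbering of the target (C1 ring-fusion CH, C2 lactone O–CH, C15 α-carbon, C16 C=O, C17 exocyclic CH2). Where the CIP letter at C2 or C12 differs between compounds, only substituent priorities have changed, not the spatial arrangement. Compounds 1, 2, 5, 12 and 17 are assumed to be purchased.

**Step 1**
Reactants: 1 4-methylpent-4-en-1-ol; 2 2-(triphenylphosphoranylidene)propanal
Product: 4 (2E)-2,6-dimethylhepta-2,6-dienal, via 4-methylpent-4-enal 3 (not isolated)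
Conditions: TEMPO (10 mol %), PhI(OAc)2, CH2Cl2, 23 °C; then 2, 40 °C
Reagents that add atoms: none
Why: the nitroxyl-catalysed oxidation stops at aldehyde 3, and the Wittig reaction of the formyl-stabilised ylide in the same flask should give the (E)-2-methyl enal because stabilised ylides react under thermodynamic control; no stereocentre is formed.

**Step 2**
Reactants: 5 ethyl (2E)-but-2-enoate
Product: 6 [(1-ethoxybuta-1,3-dien-1-yl)oxy]trimethylsilane (ketene acetal geometry inconsequential)
Conditions: LiN(iPr)2, DMPU, THF, −78 °C; Me3SiCl, −78 → 23 °C; distillation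
Reagents that add atoms: chlorotrimethylsilane, C[Si](C)(C)Cl
Why: γ-deprotonation of the crotonate gives the extended lithium enolate, which is trapped on oxygen (silyl ketene acetal formation).

**Step 3**
Reactants: 4 dienal; 6 silyl dienolate
Product: 7 ethyl (2E,6E)-5-hydroxy-6,10-dimethylundeca-2,6,10-trienoate (racemic at C13)
Conditions: BF3·OEt2 (1.1 equiv), CH2Cl2, −78 °C; aq NaHCO3
Reagents that add atoms: none
Why: vinylogous Mukaiyama aldol reaction in which the γ-carbon of the dienolate adds 1,2 to the BF3-activated enal and leaves the (E)-enoate; C13 is formed racemic and is resolved in step 4.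

**Step 4**
Reactants: 7 racemic hydroxy ester
Product: 8 ethyl (2E,5R)-5-hydroxy-5-[(2R,3R)-2-methyl-3-(3-methylbut-3-en-1-yl)oxiran-2-yl]pent-2-enoate
Conditions: Ti(OiPr)4 (0.2 equiv), D-(−)-diisopropyl tartrate (0.24 equiv), tBuOOH (0.5 equiv), 4 Å molecular sieves, CH2Cl2, −20 °C, stopped near 45 % conversion
Reagents that add atoms: tert-butyl hydroperoxide, CC(C)(C)OO
Why: Sharpless kinetic resolution, in which the D-(−)-tartrate catalyst epoxidises the (13R)-alcohol much faster than its antipode and delivers oxygen to the face that gives the erythro epoxy alcohol, so that C13 (by selection) and C12 and C11 (by hydroxyl-directed delivery) are fixed together; the (13S)-alcohol stays behind and is separated, and the enoate and isopropenyl olefins are not allylic alcohols and should not react.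

**Step 5**
Reactants: 8 epoxy alcohol
Product: 9 ethyl (2E,5R)-5-[(tert-butyldimethylsilyl)oxy]-5-[(2S,3R)-2-methyl-3-(3-methylbut-3-en-1-yl)oxiran-2-yl]pent-2-enoate
Conditions: tBuMe2SiOTf, 2,6-lutidine, CH2Cl2, −78 → 0 °C
Reagents that add atoms: tert-butyldimethylsilyl trifluoromethanesulfonate, CC(C)(C)[Si](C)(C)OS(=O)(=O)C(F)(F)F
Why: silyl ether formation with the silyl triflate and a hindered base should protect the congested secondary alcohol at low temperature without touching the epoxide.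

**Step 6**
Reactants: 9 silyl ether ester
Product: 10 (2E,5R)-5-[(tert-butyldimethylsilyl)oxy]-5-[(2S,3R)-2-methyl-3-(3-methylbut-3-en-1-yl)oxiran-2-yl]pent-2-en-1-ol
Conditions: iBu2AlH (2.5 equiv), CH2Cl2, −78 °C; aq KNaC4H4O6
Reagents that add atoms: none
Why: 1,2-reduction of the unsaturated ester by the aluminium hydride gives the (E)-allylic alcohol, the trisubstituted epoxide and the silyl ether being inert at −78 °C.

**Step 7**
Reactants: 10 allylic alcohol
Product: 11 {(2S,3S)-3-[(2R)-2-[(tert-butyldimethylsilyl)oxy]-2-[(2S,3R)-2-methyl-3-(3-methylbut-3-en-1-yl)oxiran-2-yl]ethyl]oxiran-2-yl}methanol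
Conditions: Ti(OiPr)4 (0.1 equiv), L-(+)-diethyl tartrate (0.12 equiv), tBuOOH (2 equiv), 4 Å molecular sieves, CH2Cl2, −20 °C
Reagents that add atoms: tert-butyl hydroperoxide, CC(C)(C)OO
Why: Sharpless asymmetric epoxidation, in which the L-(+)-tartrate catalyst selects one face of the (E)-allylic alcohol under reagent control and sets C2 and C1 as the (2S,3S) trans-epoxy alcohol whatever the remote centres.

**Step 8**
Reactants: 11 bis-epoxy alcohol; 12 ethoxyethyne
Product: 14 (4S,5R)-4-{(2R)-2-[(tert-butyldimethylsilyl)oxy]-2-[(2S,3R)-2-methyl-3-(3-methylbut-3-en-1-yl)oxiran-2-yl]ethyl}-5-(hydroxymethyl)oxolan-2-one, via ynol ether diol 13 (not isolated)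
Conditions: 12, nBuLi, toluene, −40 → 0 °C; Et2AlCl; then 11, 0 → 23 °C; aq KNaC4H4O6; then camphorsulfonic acid (5 mol %), wet CH2Cl2, 0 °C
Reagents that add atoms: diethyl(ethoxyethynyl)aluminium, CCOC#C[Al](CC)CC (made in the flask from 12); water, O
Why: alkynylalane opening of a 2,3-epoxy alcohol, in which the aluminium alkoxide at the C3 oxygen should deliver the ethoxyethynyl group to the distal carbon C1 with inversion (this sets C1 and places C14 cis to C3), the unassisted and neopentyl-like C11–C12 epoxide being far slower; mild acid then turns the ynol ether, through its cyclic ketene acetal with the C2 hydroxyl, into the five-membered lactone.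

**Step 9**
Reactants: 14 hydroxymethyl lactone
Product: 15 (2R,3S)-3-{(2R)-2-[(tert-butyldimethylsilyl)oxy]-2-[(2S,3R)-2-methyl-3-(3-methylbut-3-en-1-yl)oxiran-2-yl]ethyl}-5-oxooxolane-2-carbaldehyde
Conditions: Dess–Martin periodinane, NaHCO3, CH2Cl2, 0 → 23 °C
Reagents that add atoms: none
Why: Dess–Martin oxidation under bicarbonate buffer is neither acidic nor strongly basic, so the epimerisable C2 centre and the epoxide should survive.

**Step 10**
Reactants: 15 lactone aldehyde
Product: 16 (4S,5S)-4-{(2R)-2-[(tert-butyldimethylsilyl)oxy]-2-[(2S,3R)-2-methyl-3-(3-methylbut-3-en-1-yl)oxiran-2-yl]ethyl}-5-ethenyloxolan-2-one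
Conditions: Ph3PCH3Br, KN(SiMe3)2, THF, 0 °C; then 15, −78 → 0 °C
Reagents that add atoms: methylenetriphenylphosphorane, C=P(c1ccccc1)(c1ccccc1)c1ccccc1 (made in the flask from Ph3PCH3Br and KN(SiMe3)2)
Why: Wittig methylenation with the salt-free ylide at low temperature should convert the aldehyde faster than the ylide can enolise it or attack the lactone.

**Step 11**
Reactants: 17 methylidenecyclobutane
Product: 18 1-methylcyclobutene
Conditions: Na/Al2O3 (cat.), neat, 25 °C; fractional distillation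
Reagents that add atoms: none
Why: base-catalysed olefin isomerisation through the allyl anion moves the double bond into the ring, the trisubstituted endocyclic isomer being favoured at equilibrium.

**Step 12**
Reactants: 16 vinyl lactone; 18 1-methylcyclobutene
Product: 19 (1S,2R,3E,7E,11R,12S,13R)-13-[(tert-butyldimethylsilyl)oxy]-11,12-epoxy-17-norcembra-3,7-dien-16,2-olide
Conditions: RuCl2(H2IMes)(PCy3)(=CHPh) (second-generation Grubbs catalyst, 10 mol %), 18 (3 equiv, syringe pump, 8 h), toluene (2 mM in 16), 45 °C, condenser at −20 °C; then 80 °C, 12 h, argon sparge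
Reagents that add atoms: none
Why: Proposed new method: the benzylidene initiates on the C2 vinyl group of 16, its only monosubstituted olefin, and the C3 alkylidene adds to strained 18 with ruthenium on the unsubstituted ring carbon (C7) and C3 on the methyl-bearing carbon (C4), so that strain-driven cycloreversion forms the C3=C4 trisubstituted olefin and a monosubstituted C7 alkylidene, which closes on the C8 isopropenyl group and releases Ru=CH2 for the next turnover with loss of ethylene. The closest known reactions are ring-opening cross-metathesis of cyclobutenes, ring-expansion metathesis of cycloalkenes with acyclic dienes, and the head-to-tail ring-opening polymerisation of 1-methylcyclobutene to polyisoprene, which shows the same regiochemistry of addition. The 14-membered ring closes by ring-closing olefin metathesis between the C7 alkylidene and the 1,1-disubstituted C8 olefin; no stereocentre is formed and the five existing ones are not touched. Initiation on the substrate and a single insertion are needed, and slow addition of 18 into a dilute solution should secure both by keeping the cyclobutene scarce, so that each C7 alkylidene cyclises before it meets a second cyclobutene, while chain ends capped by methylidene are terminal olefins and re-enter the cycle. The regiochemistry is enforced because the reverse addition would need a disubstituted alkylidene at C4 and a tetrasubstituted C4=C8 olefin, so a mis-joined C3=C7 disubstituted olefin cannot close and is cleaved again by Ru=CH2. E geometry is needed at both new olefins: at C3=C4 the metallacyclobutane with the C2 substituent turned away from the cyclobutane methylene groups leads to the E isomer, and at C7=C8 the less strained E,E-macrocycle should be favoured when closure is kept reversible at 80 °C, Z isomers being removed on AgNO3-impregnated silica.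

**Step 13**
Reactants: 19 macrocyclic lactone
Product: 20 (1S,2R,3E,7E,11R,12S,13R,15R)-13-[(tert-butyldimethylsilyl)oxy]-17-(dimethylamino)-11,12-epoxycembra-3,7-dien-16,2-olide
Conditions: LiN(iPr)2, THF, −78 °C; CH2=NMe2+ I−, −78 → 23 °C
Reagents that add atoms: N,N-dimethylmethyleneiminium iodide, C=[N+](C)C.[I-]
Why: Mannich reaction of the lactone lithium enolate with the preformed iminium salt, the electrophile entering trans to the C14 substituent on C1; the C15 configuration is of no consequence because step 14 removes it.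

**Step 14**
Reactants: 20 Mannich base
Product: 22 (1S,2S,3E,7E,11R,12S,13R)-13-[(tert-butyldimethylsilyl)oxy]-11,12-epoxycembra-3,7,15(17)-trien-16,2-olide, via trimethylammonium iodide 21 (not isolated)
Conditions: MeI, MeOH, 23 °C; then aq NaHCO3, CH2Cl2, 23 °C
Reagents that add atoms: none
Why: exhaustive N-methylation followed by E1cB (Hofmann-type) loss of trimethylamine from the β-ammonio lactone should give the exocyclic methylene group under conditions too mild to harm the epoxide.

**Step 15**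
Reactants: 22 silyl ether
Product: 23 (1S,2S,3E,7E,11R,12R,13R)-11,12-epoxy-13-hydroxycembra-3,7,15(17)-trien-16,2-olide
Conditions: HF·pyridine, pyridine, THF, 0 → 23 °C
Reagents that add atoms: none
Why: fluoride desilylation in a pyridine-buffered, non-basic medium frees the C13 hydroxyl without forming an alkoxide, so neither conjugate addition to the methylene lactone nor epoxide opening is expected.

**Step 16**
Reactants: 23 alcohol
Product: 24 (1S,2S,3E,7E,11R,12S,13R)-13-acetoxy-11,12-epoxycembra-3,7,15(17)-trien-16,2-olide (CNP0146076.4)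
Conditions: Ac2O, pyridine, DMAP (cat.), CH2Cl2, 0 → 23 °C
Reagents that add atoms: acetic anhydride, CC(=O)OC(C)=O
Why: DMAP-catalysed acylation of the secondary alcohol gives the acetate without affecting the other functional groups.

**Compound list**
1 | 4-methylpent-4-en-1-ol | C=C(C)CCCO | starting material
2 | 2-(triphenylphosphoranylidene)propanal | CC(C=O)=P(c1ccccc1)(c1ccccc1)c1ccccc1 | starting material
3 | 4-methylpent-4-enal | C=C(C)CCC=O | intermediate
4 | (2E)-2,6-dimethylhepta-2,6-dienal | O=C/C(C)=C/CCC(C)=C | intermediate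
5 | ethyl (2E)-but-2-enoate | C/C=C/C(=O)OCC | starting material
6 | [(1-ethoxybuta-1,3-dien-1-yl)oxy]trimethylsilane | CCOC(=CC=C)O[Si](C)(C)C | intermediate
7 | ethyl (2E,6E)-5-hydroxy-6,10-dimethylundeca-2,6,10-trienoate (racemic) | CCOC(=O)/C=C/CC(O)/C(C)=C/CCC(C)=C | intermediate
8 | ethyl (2E,5R)-5-hydroxy-5-[(2R,3R)-2-methyl-3-(3-methylbut-3-en-1-yl)oxiran-2-yl]pent-2-enoate | CCOC(=O)/C=C/C[C@@H](O)[C@@]1(C)O[C@@H]1CCC(C)=C | intermediate
9 | ethyl (2E,5R)-5-[(tert-butyldimethylsilyl)oxy]-5-[(2S,3R)-2-methyl-3-(3-methylbut-3-en-1-yl)oxiran-2-yl]pent-2-enoate | CCOC(=O)/C=C/C[C@@H](O[Si](C)(C)C(C)(C)C)[C@@]1(C)O[C@@H]1CCC(C)=C | intermediate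
10 | (2E,5R)-5-[(tert-butyldimethylsilyl)oxy]-5-[(2S,3R)-2-methyl-3-(3-methylbut-3-en-1-yl)oxiran-2-yl]pent-2-en-1-ol | OC/C=C/C[C@@H](O[Si](C)(C)C(C)(C)C)[C@@]1(C)O[C@@H]1CCC(C)=C | intermediate
11 | {(2S,3S)-3-[(2R)-2-[(tert-butyldimethylsilyl)oxy]-2-[(2S,3R)-2-methyl-3-(3-methylbut-3-en-1-yl)oxiran-2-yl]ethyl]oxiran-2-yl}methanol | OC[C@@H]1O[C@H]1C[C@@H](O[Si](C)(C)C(C)(C)C)[C@@]2(C)O[C@@H]2CCC(C)=C | intermediate
12 | ethoxyethyne | CCOC#C | starting material
13 | (2R,3S,5R)-5-[(tert-butyldimethylsilyl)oxy]-3-(ethoxyethynyl)-5-[(2S,3R)-2-methyl-3-(3-methylbut-3-en-1-yl)oxiran-2-yl]pentane-1,2-diol | OC[C@H](O)[C@H](C#COCC)C[C@@H](O[Si](C)(C)C(C)(C)C)[C@@]1(C)O[C@@H]1CCC(C)=C | intermediate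
14 | (4S,5R)-4-{(2R)-2-[(tert-butyldimethylsilyl)oxy]-2-[(2S,3R)-2-methyl-3-(3-methylbut-3-en-1-yl)oxiran-2-yl]ethyl}-5-(hydroxymethyl)oxolan-2-one | O=C1C[C@H](C[C@@H](O[Si](C)(C)C(C)(C)C)[C@@]2(C)O[C@@H]2CCC(C)=C)[C@H](CO)O1 | intermediate
15 | (2R,3S)-3-{(2R)-2-[(tert-butyldimethylsilyl)oxy]-2-[(2S,3R)-2-methyl-3-(3-methylbut-3-en-1-yl)oxiran-2-yl]ethyl}-5-oxooxolane-2-carbaldehyde | O=C1C[C@H](C[C@@H](O[Si](C)(C)C(C)(C)C)[C@@]2(C)O[C@@H]2CCC(C)=C)[C@H](C=O)O1 | intermediate
16 | (4S,5S)-4-{(2R)-2-[(tert-butyldimethylsilyl)oxy]-2-[(2S,3R)-2-methyl-3-(3-methylbut-3-en-1-yl)oxiran-2-yl]ethyl}-5-ethenyloxolan-2-one | O=C1C[C@H](C[C@@H](O[Si](C)(C)C(C)(C)C)[C@@]2(C)O[C@@H]2CCC(C)=C)[C@H](C=C)O1 | intermediate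
17 | methylidenecyclobutane | C=C1CCC1 | starting material
18 | 1-methylcyclobutene | CC1=CCC1 | intermediate
19 | (1S,2R,3E,7E,11R,12S,13R)-13-[(tert-butyldimethylsilyl)oxy]-11,12-epoxy-17-norcembra-3,7-dien-16,2-olide | C1C(=O)O[C@H]2/C=C(\C)CC/C=C(\C)CC[C@H]3O[C@]3(C)[C@H](O[Si](C)(C)C(C)(C)C)C[C@@H]12 | intermediate
20 | (1S,2R,3E,7E,11R,12S,13R,15R)-13-[(tert-butyldimethylsilyl)oxy]-17-(dimethylamino)-11,12-epoxycembra-3,7-dien-16,2-olide | CN(C)C[C@@H]1C(=O)O[C@H]2/C=C(\C)CC/C=C(\C)CC[C@H]3O[C@]3(C)[C@H](O[Si](C)(C)C(C)(C)C)C[C@@H]12 | intermediate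
21 | (1S,2R,3E,7E,11R,12S,13R,15R)-13-[(tert-butyldimethylsilyl)oxy]-11,12-epoxy-17-(trimethylammonio)cembra-3,7-dien-16,2-olide iodide | C[N+](C)(C)C[C@@H]1C(=O)O[C@H]2/C=C(\C)CC/C=C(\C)CC[C@H]3O[C@]3(C)[C@H](O[Si](C)(C)C(C)(C)C)C[C@@H]12.[I-] | intermediate
22 | (1S,2S,3E,7E,11R,12S,13R)-13-[(tert-butyldimethylsilyl)oxy]-11,12-epoxycembra-3,7,15(17)-trien-16,2-olide | C=C1C(=O)O[C@H]2/C=C(\C)CC/C=C(\C)CC[C@H]3O[C@]3(C)[C@H](O[Si](C)(C)C(C)(C)C)C[C@@H]12 | intermediate
23 | (1S,2S,3E,7E,11R,12R,13R)-11,12-epoxy-13-hydroxycembra-3,7,15(17)-trien-16,2-olide | C=C1C(=O)O[C@H]2/C=C(\C)CC/C=C(\C)CC[C@H]3O[C@]3(C)[C@H](O)C[C@@H]12 | intermediate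
24 | (1S,2S,3E,7E,11R,12S,13R)-13-acetoxy-11,12-epoxycembra-3,7,15(17)-trien-16,2-olide (CNP0146076.4) | C=C1C(=O)O[C@H]2/C=C(\C)CC/C=C(\C)CC[C@H]3O[C@]3(C)[C@H](OC(C)=O)C[C@@H]12 | target

**Count**
Total step count: 16. Longest linear sequence: 14 steps (steps 1, 3 to 10, 12 to 16); steps 2 and 11 are side branches.

**Steps most likely to fail**

Step 12. What may go wrong: the catalyst may polymerise the cyclobutene before it loads onto the substrate, more than one C5 unit may be inserted, or the new olefins may close with Z geometry. Fallback (known chemistry; sets out from 14, returns at 19): the isopropenyl group is the only olefin of 14. Cross-metathesis with purchased 2-methylhexa-1,5-diene (C=C(C)CCC=C, excess; RuCl2(H2IMes)(PCy3)(=CHPh), CH2Cl2, 40 °C) should join C8 to the monosubstituted end of the diene and give the chain-extended hydroxymethyl lactone F1, with C7=C8 in place and the E isomer separated. Oxidation as in step 9 should give the chain-extended aldehyde F2, and methylenation as in step 10 the chain-extended vinyl lactone F3. Ordinary macrocyclic ring-closing metathesis between the C2 vinyl group and the C4 methylidene terminus (same catalyst, toluene, 80 °C, 1 mM) then closes C3=C4 and delivers 19.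

Step 8. What may go wrong: alkynyl transfer to the C11–C12 epoxide, Lewis-acid rearrangement of the silyloxy epoxide, or attack at C2 instead of C1. Fallback (sets out from 7, returns at 16): the C11–C12 epoxide is introduced only after the lactone is built.
- Racemic 7 is resolved in the opposite sense (Ti(OiPr)4, L-(+)-diisopropyl tartrate, tBuOOH, past half conversion), which leaves the (13R)-allylic alcohol F4 and consumes its antipode as the enantiomeric epoxy alcohol F5.
- Silylation as in step 5 gives the silyl ether ester F6, and iBu2AlH reduction the dienyl allylic alcohol F7.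
- Sharpless epoxidation with L-(+)-diethyl tartrate gives the mono-epoxy alcohol F8, which now holds a single epoxide.
- The alane of step 8 gives the olefinic ynol ether diol F9, and acid the olefinic hydroxymethyl lactone F10.
- Oxidation gives the olefinic lactone aldehyde F11 and methylenation the olefinic vinyl lactone F12.
- HF·pyridine frees the allylic alcohol lactone F13.
- Hydroxyl-directed epoxidation in the matched sense (Ti(OiPr)4, D-(−)-diisopropyl tartrate, tBuOOH) gives the epoxy alcohol lactone F14.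
- tBuMe2SiOTf with 2,6-lutidine returns 16.

Step 10. What may go wrong: base-induced epimerisation at C2 of the α-acyloxy aldehyde during oxidation and olefination, giving the trans-lactone. Fallback (sets out from 13, returns at 16): no aldehyde is made. The ynol ether diol 13 is kept before lactonisation and its primary hydroxyl is sulfonylated selectively (TsCl, Et3N, Bu2SnO cat.) to the primary tosylate F15. K2CO3 in MeOH closes the terminal epoxide F16 with retention at C2. Dimethylsulfonium methylide (Me3S+ I−, nBuLi, THF, −10 °C) opens it at C3 and eliminates to the vinyl carbinol F17. The acid treatment of step 8 then lactonises the ynol ether directly to 16.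

**Further compounds**
F1 | step 12 | (4S,5R)-4-{(2R)-2-[(tert-butyldimethylsilyl)oxy]-2-[(2S,3R)-3-[(3E)-3,7-dimethylocta-3,7-dien-1-yl]-2-methyloxiran-2-yl]ethyl}-5-(hydroxymethyl)oxolan-2-one | O=C1C[C@H](C[C@@H](O[Si](C)(C)C(C)(C)C)[C@@]2(C)O[C@@H]2CC/C(C)=C/CCC(C)=C)[C@H](CO)O1
F2 | step 12 | (2R,3S)-3-{(2R)-2-[(tert-butyldimethylsilyl)oxy]-2-[(2S,3R)-3-[(3E)-3,7-dimethylocta-3,7-dien-1-yl]-2-methyloxiran-2-yl]ethyl}-5-oxooxolane-2-carbaldehyde | O=C1C[C@H](C[C@@H](O[Si](C)(C)C(C)(C)C)[C@@]2(C)O[C@@H]2CC/C(C)=C/CCC(C)=C)[C@H](C=O)O1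
F3 | step 12 | (4S,5S)-4-{(2R)-2-[(tert-butyldimethylsilyl)oxy]-2-[(2S,3R)-3-[(3E)-3,7-dimethylocta-3,7-dien-1-yl]-2-methyloxiran-2-yl]ethyl}-5-ethenyloxolan-2-one | O=C1C[C@H](C[C@@H](O[Si](C)(C)C(C)(C)C)[C@@]2(C)O[C@@H]2CC/C(C)=C/CCC(C)=C)[C@H](C=C)O1
F4 | step 8 | ethyl (2E,5R,6E)-5-hydroxy-6,10-dimethylundeca-2,6,10-trienoate | CCOC(=O)/C=C/C[C@@H](O)/C(C)=C/CCC(C)=C
F5 | step 8 | ethyl (2E,5S)-5-hydroxy-5-[(2S,3S)-2-methyl-3-(3-methylbut-3-en-1-yl)oxiran-2-yl]pent-2-enoate | CCOC(=O)/C=C/C[C@H](O)[C@]1(C)O[C@H]1CCC(C)=C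
F6 | step 8 | ethyl (2E,5R,6E)-5-[(tert-butyldimethylsilyl)oxy]-6,10-dimethylundeca-2,6,10-trienoate | CCOC(=O)/C=C/C[C@@H](O[Si](C)(C)C(C)(C)C)/C(C)=C/CCC(C)=C
F7 | step 8 | (2E,5R,6E)-5-[(tert-butyldimethylsilyl)oxy]-6,10-dimethylundeca-2,6,10-trien-1-ol | OC/C=C/C[C@@H](O[Si](C)(C)C(C)(C)C)/C(C)=C/CCC(C)=C
F8 | step 8 | {(2S,3S)-3-[(2R,3E)-2-[(tert-butyldimethylsilyl)oxy]-3,7-dimethylocta-3,7-dien-1-yl]oxiran-2-yl}methanol | OC[C@@H]1O[C@H]1C[C@@H](O[Si](C)(C)C(C)(C)C)/C(C)=C/CCC(C)=C
F9 | step 8 | (2R,3S,5R,6E)-5-[(tert-butyldimethylsilyl)oxy]-3-(ethoxyethynyl)-6,10-dimethylundeca-6,10-diene-1,2-diol | OC[C@H](O)[C@H](C#COCC)C[C@@H](O[Si](C)(C)C(C)(C)C)/C(C)=C/CCC(C)=C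
F10 | step 8 | (4S,5R)-4-[(2R,3E)-2-[(tert-butyldimethylsilyl)oxy]-3,7-dimethylocta-3,7-dien-1-yl]-5-(hydroxymethyl)oxolan-2-one | O=C1C[C@H](C[C@@H](O[Si](C)(C)C(C)(C)C)/C(C)=C/CCC(C)=C)[C@H](CO)O1
F11 | step 8 | (2R,3S)-3-[(2R,3E)-2-[(tert-butyldimethylsilyl)oxy]-3,7-dimethylocta-3,7-dien-1-yl]-5-oxooxolane-2-carbaldehyde | O=C1C[C@H](C[C@@H](O[Si](C)(C)C(C)(C)C)/C(C)=C/CCC(C)=C)[C@H](C=O)O1
F12 | step 8 | (4S,5S)-4-[(2R,3E)-2-[(tert-butyldimethylsilyl)oxy]-3,7-dimethylocta-3,7-dien-1-yl]-5-ethenyloxolan-2-one | O=C1C[C@H](C[C@@H](O[Si](C)(C)C(C)(C)C)/C(C)=C/CCC(C)=C)[C@H](C=C)O1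
F13 | step 8 | (4S,5S)-5-ethenyl-4-[(2R,3E)-2-hydroxy-3,7-dimethylocta-3,7-dien-1-yl]oxolan-2-one | O=C1C[C@H](C[C@@H](O)/C(C)=C/CCC(C)=C)[C@H](C=C)O1
F14 | step 8 | (4S,5S)-5-ethenyl-4-{(2R)-2-hydroxy-2-[(2R,3R)-2-methyl-3-(3-methylbut-3-en-1-yl)oxiran-2-yl]ethyl}oxolan-2-one | O=C1C[C@H](C[C@@H](O)[C@@]2(C)O[C@@H]2CCC(C)=C)[C@H](C=C)O1
F15 | step 10 | (2R,3S,5R)-5-[(tert-butyldimethylsilyl)oxy]-3-(ethoxyethynyl)-2-hydroxy-5-[(2S,3R)-2-methyl-3-(3-methylbut-3-en-1-yl)oxiran-2-yl]pentyl 4-methylbenzenesulfonate | Cc1ccc(cc1)S(=O)(=O)OC[C@H](O)[C@H](C#COCC)C[C@@H](O[Si](C)(C)C(C)(C)C)[C@@]2(C)O[C@@H]2CCC(C)=C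
F16 | step 10 | (2R)-2-{(1S,3R)-3-[(tert-butyldimethylsilyl)oxy]-1-(ethoxyethynyl)-3-[(2S,3R)-2-methyl-3-(3-methylbut-3-en-1-yl)oxiran-2-yl]propyl}oxirane | C1O[C@@H]1[C@H](C#COCC)C[C@@H](O[Si](C)(C)C(C)(C)C)[C@@]2(C)O[C@@H]2CCC(C)=C
F17 | step 10 | (3S,4S,6R)-6-[(tert-butyldimethylsilyl)oxy]-4-(ethoxyethynyl)-6-[(2S,3R)-2-methyl-3-(3-methylbut-3-en-1-yl)oxiran-2-yl]hex-1-en-3-ol | C=C[C@H](O)[C@H](C#COCC)C[C@@H](O[Si](C)(C)C(C)(C)C)[C@@]1(C)O[C@@H]1CCC(C)=C
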